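Everything rests on one disconnection: the C9–O bond of the target is made directly on commercial parthenolide, used as purchased (ten-membered carbocycle with an E C1=C10 alkene, the C4–C5 oxirane and the trans-fused α-methylene lactone ring). The key step exploits the C9 methylene of that carbocycle, allylic to C1=C10 and next to C8, while the oxirane ring masks the second alkene. One enzymatic C–H hydroxylation gives 9-hydroxyparthenolide; the carbinol then serves as a ketone that relays oxygen to C8, both pseudo-axial oxygens are fixed by SN2 inversion, SeO2 converts C14 into the ester-bearing ring-cis C1=C10 unit, and the oxirane is deoxygenated last.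

Key step: step 1

Assumption: in the crown conformation of these parthenolide-type rings the 8β and 9α positions are pseudo-axial, so the electrophile at C8 is taken to enter from the outer (equatorial) direction and both oxygens are then placed by SN2 inversion; the configurations of 5 and 8 are to be confirmed before steps 4 and 6.

Step 1
Reactants: 1 parthenolide
Product: 2 (9S)-9β-hydroxyparthenolide
Conditions: C9-selective engineered CYP102A1 (P450 BM3) variant from E. coli (lysate), NADP+ (cat.), phosphite dehydrogenase, Na2HPO3, air, K2HPO4/KH2PO4 buffer pH 8.0, DMSO (2% v/v), rt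
Reagents that add atoms: dioxygen, O=O
Why: The oxo-iron species of the heme abstracts a hydrogen atom from C9 and the carbon radical recombines with the iron-bound hydroxyl (radical rebound); the closest known reaction type is the site-selective C9 or C14 hydroxylation of parthenolide itself by evolved variants of this enzyme. No ring is formed. The new C9 stereocentre (9S, hydroxyl β and pseudo-equatorial) is controlled by the orientation of the substrate in the active site, which presents the outward-pointing hydrogen to the oxidant and returns OH on the same face. The step needs selectivity for C9 over the allylic C2, C3, C14 and C15 hydrogens and over epoxidation of C1=C10; nothing in the substrate provides this, it comes from the evolved binding pocket, and the C4–C5 oxirane only removes the second alkene from competition. The 9S configuration is not that of the target and is erased on purpose in step 2.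

Step 2
Reactants: 2 (9S)-9β-hydroxyparthenolide
Product: 3 9-oxoparthenolide
Conditions: Dess–Martin periodinane, pyridine, CH2Cl2, 0 °C to rt
Reagents that add atoms: none
Why: Dess–Martin oxidation of the secondary allylic carbinol to the C9 enone under pyridine-buffered conditions that spare the oxirane and the α-methylene lactone; the enzyme-set 9S centre is removed here and no new stereocentre arises.

Step 3
Reactants: 3 9-oxoparthenolide
Product: 5 8α-hydroxy-9-oxoparthenolide, via potassium C8-enolate 4 (not isolated)
Conditions: KN(SiMe3)2, THF, −78 °C; 2-(phenylsulfonyl)-3-phenyloxaziridine, −78 °C; AcOH quench at −78 °C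
Reagents that add atoms: 2-(phenylsulfonyl)-3-phenyloxaziridine, O=S(=O)(c1ccccc1)N1OC1c1ccccc1
Why: Enolate hydroxylation with an N-sulfonyloxaziridine (Davis oxidation): the only α-hydrogens of the ketone are on C8, and the oxidant should attack the cross-conjugated potassium enolate from the outer α face, anti to the C6–C7 ring bond and away from the C14 methyl group, which sets C8 as the pseudo-equatorial 8α (8R) carbinol.

Step 4
Reactants: 5 8α-hydroxy-9-oxoparthenolide; 6 methacrylic acid
Product: 7 8β-methacryloyloxy-9-oxoparthenolide
Conditions: PPh3, DIAD, toluene/THF, 0 °C to rt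
Reagents that add atoms: methacrylic acid, C=C(C)C(=O)O
Why: Mitsunobu esterification: methacrylate displaces the oxyphosphonium leaving group in an SN2 reaction that the neighbouring carbonyl accelerates, so C8 is inverted from 8α to the pseudo-axial 8β (8S) ester required by the target.

Step 5
Reactants: 7 8β-methacryloyloxy-9-oxoparthenolide
Product: 8 9β-hydroxy-8β-methacryloyloxyparthenolide
Conditions: NaBH4, CeCl3·7H2O, MeOH/THF, −78 °C
Reagents that add atoms: none
Why: Luche 1,2-reduction, which leaves the α-methylene lactone and the methacrylate alone; hydride should add along the axial trajectory on the α face, antiperiplanar to the C8–O bond (polar Felkin–Anh) and away from the C14 methyl group, giving the pseudo-equatorial 9β (9R) alcohol cis to the ester.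

Step 6
Reactants: 8 9β-hydroxy-8β-methacryloyloxyparthenolide
Product: 10 9α-hydroxy-8β-methacryloyloxyparthenolide, via 9α-formate 9 (not isolated)
Conditions: PPh3, DIAD, HCO2H, THF, 0 °C; then KHCO3 (cat.), MeOH, 0 °C
Reagents that add atoms: formic acid, O=CO
Why: Mitsunobu inversion of the allylic carbinol: formate attacks C9 from the α face with SN2 inversion (the cis C8 ester cannot participate), and the labile formate is cleaved in the same flask by bicarbonate-catalysed methanolysis that the hindered methacrylate survives, which fixes the 9α (9S) hydroxyl trans to the C8 ester.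

Step 7
Reactants: 10 9α-hydroxy-8β-methacryloyloxyparthenolide
Product: 11 9α,14-dihydroxy-8β-methacryloyloxy-1(10)-cis-parthenolide (1(10)Z; C2 and C9 on the same side of C1=C10)
Conditions: SeO2 (0.3 equiv), t-BuOOH, CH2Cl2, rt
Reagents that add atoms: selenium dioxide, O=[Se]=O; tert-butyl hydroperoxide, CC(C)(C)OO
Why: SeO2 allylic oxidation (ene reaction followed by [2,3]-sigmatropic shift): the C14 methyl on the more substituted alkene carbon reacts in preference to the C9 methine, the [2,3] shift re-forms C1=C10 in the less strained ring-cis geometry as documented for parthenolide under these conditions, and the oxirane keeps C3 and C15 from being oxidised; no sp3 stereocentre changes.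

Step 8
Reactants: 11 9α,14-dihydroxy-8β-methacryloyloxy-1(10)-cis-parthenolide
Product: 12 9α-hydroxy-8β-methacryloyloxy-14-oxo-1(10)-cis-parthenolide (C14 aldehyde)
Conditions: TEMPO (cat.), PhI(OAc)2, CH2Cl2, rt
Reagents that add atoms: none
Why: TEMPO oxoammonium oxidation, which is selective for the primary allylic alcohol over the hindered secondary C9 carbinol and stops at the enal.

Step 9
Reactants: 12 C14 aldehyde
Product: 13 9α-hydroxy-8β-methacryloyloxy-1(10)-cis-parthenolid-14-oic acid
Conditions: NaClO2, NaH2PO4, 2-methyl-2-butene, t-BuOH/H2O, 0 °C to rt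
Reagents that add atoms: sodium chlorite NaClO2, [Na+].[O-]Cl=O
Why: Pinnick oxidation of the enal to the acid; 2-methyl-2-butene removes HOCl before it can add to the alkenes, and neither the alkene geometry nor any stereocentre is touched.

Step 10
Reactants: 13 C14 acid; 14 iodomethane
Product: 15 methyl 9α-hydroxy-8β-methacryloyloxy-1(10)-cis-parthenolid-14-oate (the 4α,5β-epoxide of the target)
Conditions: KHCO3, DMF, rt
Reagents that add atoms: iodomethane, CI
Why: O-Alkylation of the carboxylate with a weak base, chosen because diazoalkanes would undergo cycloaddition with the α-methylene lactone and stronger bases would invite acyl migration or conjugate addition.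

Step 11
Reactants: 15 methyl ester epoxide
Product: 16 target (8β-methacryloyloxy-9α-hydroxy-1(10)-cis,4E-germacra-1(10),4,11(13)-trien-12,6α-olid-14-oic acid methyl ester)
Conditions: Ph3P=Se, CF3CO2H, CH2Cl2, rt
Reagents that add atoms: none
Why: Stereospecific oxirane deoxygenation with Ph3P=Se and acid: anti opening by selenium and a second inversion on closure to the episelenide, which extrudes selenium, give the alkene with the geometry of the trans oxirane (4E), while the ester-conjugated C1=C10 bond is too electron-poor to attack the protonated oxirane across the ring.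

Compound list
1 | parthenolide (4α,5β-epoxy-germacra-1(10)E,11(13)-dien-12,6α-olide) | C1[C@H]2C(=C)C(=O)O[C@@H]2[C@H]3O[C@]3(C)CC/C=C(\C)C1 | starting material
2 | (9S)-9β-hydroxyparthenolide | C1[C@H]2C(=C)C(=O)O[C@@H]2[C@H]3O[C@]3(C)CC/C=C(\C)[C@H]1O | intermediate
3 | 9-oxoparthenolide | C1[C@H]2C(=C)C(=O)O[C@@H]2[C@H]3O[C@]3(C)CC/C=C(\C)C1=O | intermediate
4 | potassium C8-enolate of 3 (C8=C9 ring-cis) | [K+].[O-]/C1=C/[C@H]2C(=C)C(=O)O[C@@H]2[C@H]3O[C@]3(C)CC/C=C1\C | intermediate
5 | 8α-hydroxy-9-oxoparthenolide (8R) | O[C@@H]1[C@H]2C(=C)C(=O)O[C@@H]2[C@H]3O[C@]3(C)CC/C=C(\C)C1=O | intermediate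
6 | methacrylic acid | C=C(C)C(=O)O | starting material
7 | 8β-methacryloyloxy-9-oxoparthenolide (8S) | C=C(C)C(=O)O[C@H]1[C@H]2C(=C)C(=O)O[C@@H]2[C@H]3O[C@]3(C)CC/C=C(\C)C1=O | intermediate
8 | 9β-hydroxy-8β-methacryloyloxyparthenolide (8S,9R) | C=C(C)C(=O)O[C@H]1[C@H]2C(=C)C(=O)O[C@@H]2[C@H]3O[C@]3(C)CC/C=C(\C)[C@H]1O | intermediate
9 | 9α-formyloxy-8β-methacryloyloxyparthenolide | C=C(C)C(=O)O[C@H]1[C@H]2C(=C)C(=O)O[C@@H]2[C@H]3O[C@]3(C)CC/C=C(\C)[C@@H]1OC=O | intermediate
10 | 9α-hydroxy-8β-methacryloyloxyparthenolide (8S,9S) | C=C(C)C(=O)O[C@H]1[C@H]2C(=C)C(=O)O[C@@H]2[C@H]3O[C@]3(C)CC/C=C(\C)[C@@H]1O | intermediate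
11 | 9α,14-dihydroxy-8β-methacryloyloxy-1(10)-cis-parthenolide | C=C(C)C(=O)O[C@H]1[C@H]2C(=C)C(=O)O[C@@H]2[C@H]3O[C@]3(C)CC/C=C(/CO)[C@@H]1O | intermediate
12 | 9α-hydroxy-8β-methacryloyloxy-14-oxo-1(10)-cis-parthenolide | C=C(C)C(=O)O[C@H]1[C@H]2C(=C)C(=O)O[C@@H]2[C@H]3O[C@]3(C)CC/C=C(/C=O)[C@@H]1O | intermediate
13 | 9α-hydroxy-8β-methacryloyloxy-1(10)-cis-parthenolid-14-oic acid | C=C(C)C(=O)O[C@H]1[C@H]2C(=C)C(=O)O[C@@H]2[C@H]3O[C@]3(C)CC/C=C(/C(=O)O)[C@@H]1O | intermediate
14 | iodomethane | CI | starting material
15 | methyl 9α-hydroxy-8β-methacryloyloxy-1(10)-cis-parthenolid-14-oate | C=C(C)C(=O)O[C@H]1[C@H]2C(=C)C(=O)O[C@@H]2[C@H]3O[C@]3(C)CC/C=C(/C(=O)OC)[C@@H]1O | intermediate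
16 | CNP0282644.1 | C=C(C)C(=O)O[C@H]1[C@H]2C(=C)C(=O)O[C@@H]2/C=C(\C)CC/C=C(/C(=O)OC)[C@@H]1O | target

Total steps: 11. Longest linear sequence: 11 steps (1 to 16).

Steps most likely to fail

Step 3. The oxidant may enter the enolate partly or mainly on the β face, so that the 8β ketol forms and the inversion of step 4 would deliver the wrong ester. The fallback sets out from 3 and returns at 7: the oxidation is run as before, the epimeric ketol 8β-hydroxy-9-oxoparthenolide F1 is separated and acylated with retention using methacrylic anhydride (C=C(C)C(=O)OC(=O)C(C)=C), DMAP and Et3N in CH2Cl2 at 0 °C, which gives 7 without any displacement at C8.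

Step 4. The SN2 displacement at the hindered α-keto carbinol may stall, or the oxyphosphonium intermediate may collapse through the acyloxyphosphonium (retention) channel or enolise and epimerise. The fallback sets out from 3 and returns at 7: the potassium enolate 4 is brominated at −78 °C with N-bromosuccinimide on its outer face to give 8α-bromo-9-oxoparthenolide F2, and the bromide is displaced with inversion by cesium methacrylate (from 6 and Cs2CO3) in DMF at 0 °C, a halide displacement that needs no phosphine.

Step 6. The allylic oxyphosphonium ion may ionise, react at C1 (SN2′) or eliminate, and the cis hydroxy ester 8 may undergo acyl migration before activation. The fallback sets out from 7 and returns at 10: ketone 7 is reduced with an NADPH-dependent ketoreductase chosen from a commercial panel for hydride delivery to the β face of C9 (NADP+, i-PrOH as hydride source, K2HPO4/KH2PO4 buffer pH 7, 30 °C), so that catalyst control sets the 9α (9S) carbinol directly and 8 is bypassed; no new compound arises (F0).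

Further compounds
F1 | step 3 | 8β-hydroxy-9-oxoparthenolide | O[C@H]1[C@H]2C(=C)C(=O)O[C@@H]2[C@H]3O[C@]3(C)CC/C=C(\C)C1=O
F2 | step 4 | 8α-bromo-9-oxoparthenolide | Br[C@@H]1[C@H]2C(=C)C(=O)O[C@@H]2[C@H]3O[C@]3(C)CC/C=C(\C)C1=O
F0 | step 6 | none | none
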